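Temperature separates zeta, epsilon and beta, which share one charge, and gamma changes it halfway, so I needed a number that moves with temperature and can be carried across unlike charges.

| setting | autumn | midnight | zeta | epsilon | beta | gamma |
|---|---|---|---|---|---|---|
| starting material | 0.15 M | 0.60 M | 0.30 M | 0.30 M | 0.30 M | 0.30 M |
| reagent | 0.18 M | 0.18 M | 0.180 M | 0.180 M | 0.180 M | 0.180 M |
| second substrate | 0.30 M | 0.30 M | 0.300 M | 0.300 M | 0.300 M | 0.300 M |
| third substrate | 0.060 M | 0.060 M | 0.0600 M | 0.0600 M | 0.0600 M | 0.0600 M |
| temperature | 12 °C | 29 °C | 35 °C | 20 °C | 5 °C |  |
| remark | run made earlier | run made earlier |  |  |  | at 35 °C until 2.5 min, from then on at 5 °C |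
| time |  |  | 5.0 min | 5.0 min | 5.0 min | 5.0 min |

- autumn (time / min: target / %): 4.00: 20.3; 8.00: 21.6; 12.0: 20.2; 15.0: 22.6
- midnight (time / min: target / %): 1.33: 9.2; 2.50: 9.1; 4.00: 9.1; 5.00: 9.7

(standard deviation of a reading: 1 percentage point)

- the flask that comes out highest in amount of target, in percent of the starting material charged, or "all alike" when all lie within 1.5 percentage points (zeta / epsilon / beta / gamma / all alike)
- target at the end, in percent of the starting material charged, zeta
- target at the end, in percent of the starting material charged, epsilon
- target at the end, in percent of the starting material charged, beta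
- target at the end, in percent of the starting material charged, gamma



Both runs were flat from their first reading, so I drew the curve of target against time as a rise, a knee and a level. The mean levels read:

autumn 21.2%, midnight 9.28%

The slope at the start in the midnight run was at least its level over its first reading time, 0.0698 min⁻¹ of the charge, and the knee lay before 1.33 min. The level was what I had to reckon.

Reagent was the limiting reagent, charged at 0.180 M against 0.660 M of substrates together in the new flasks. For my zero of the scale I gave every substrate molecule even odds, so that each substrate loses the same fraction of its charge, reagent over total substrate. I called this the even share: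

autumn 35.3%, midnight 18.8%, new flasks 27.3%

The level over the even share is a selectivity factor, which I called the capture ratio:

autumn 0.600, midnight 0.495

The levels differ by a factor 2.28 and the even shares by 1.88, so the ratio carries what remains, as a reading with the scatter of its runs. I took its logarithm as straight in temperature:

35 °C: 0.462, level 12.6%
20 °C: 0.548, level 14.9%

The capture ratio at 5 °C came to 0.650, which gives beta a level of 17.7%, the highest of my values.

The midnight run read level by 1.33 min, earlier than gamma's change at 2.5 min. Readings flat at one temperature could not show what cooling does to a level, so this was an assumption that the runs never tested: I supposed that gamma kept what stood at its change, and set it at zeta's 12.6%.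

The forecast gave 9% for zeta, 14.3% for epsilon, 21.5% for beta and 14% for gamma, with beta highest, and said “Gamma separates the two”; my reckoning gave other numbers, and among them set gamma level with zeta.

The flasks gave 12.5% in zeta, 15.1% in epsilon, 18.2% in beta and 12.5% in gamma, so beta came out highest. In gamma at the change, 2.50 min, reagent stood at 0% and target at 12.5%. Beta's capture ratio came to 0.667, beside my 0.650.

    third substrate + reagent → third product (k = 0.837 L mol⁻¹ s⁻¹, Ea = 45.0 kJ mol⁻¹)
    second substrate + reagent → second product (k = 0.389 L mol⁻¹ s⁻¹, Ea = 57.0 kJ mol⁻¹)
    starting material + reagent → target (k = 0.232 L mol⁻¹ s⁻¹, Ea = 39.0 kJ mol⁻¹)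
    2 starting material → self-condensation product (k = 0.165 L mol⁻¹ s⁻¹, Ea = 44.0 kJ mol⁻¹)
    (constants at 20 °C)

For a neighbour of beta charged with 0.75 M of starting material, the even share was 16.2%, and my capture ratio of 0.650 made that 10.5%. The computed neighbour gave 11.1%.

The readings are calculated for an exercise; scatter was added.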